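**Plan**
- Retrosynthetic cuts, in order: C4a–C5 and C8–C8a of the naphthazarin (both at once), then the two quinone carbonyls of ring A (back to aryl methyl ethers), the ester C–O bond, the C1'–H bond (back to a ketone) and the aryl–C1' bond.
- Enabling feature: the ring made of C4a, C5, C6, C7, C8 and C8a carries no carbon substituent and has oxygen at both peri positions C5 and C8. C5–C8 is therefore a four-carbon succinyl unit laid onto a benzoquinone, and because the naphthazarin tautomers interconvert, either orientation of that unit gives the same compound.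
- Forward order: the side chain is joined to a dimethoxyarene (aryllithium plus Weinreb amide), the ketone is reduced, the carbinol is acylated and the arene is oxidised to the benzoquinone that becomes ring A. The dihydroxy ring is closed last by cycloaddition of 2,5-bis(trimethylsilyloxy)furan and collapse of the oxygen bridge.
- Stereochemistry: the only stereocentre, C1' (R), comes from a reagent-controlled (+)-DIP-Cl reduction of the aryl ketone. It is carried unchanged, because the ester is made by O-acylation and the C1'–O bond is never broken.

Key step: step 7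

Assumption: both pentenoic acids and (+)-DIP-Cl are taken as catalogue chemicals, and the naphthazarin is written as the given 5,8-dihydroxy-1,4-dione tautomer, the tautomers being one compound in practice. C1' is the carbinol carbon of the side chain; ring positions of the product use naphthalene numbering.

**Route**

Step 1
Reactants: 1 4-methylpent-3-enoic acid
Product: 3 N-methoxy-N,4-dimethylpent-3-enamide, via acyl imidazolide 2 (not isolated)
Conditions: CDI, CH2Cl2, 0 °C → rt; then MeNH(OMe)·HCl, rt
Reagents that add atoms: N,O-dimethylhydroxylamine hydrochloride, CNOC.Cl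
Why: Weinreb amide formation through the CDI-derived acyl imidazolide 2 is a near-neutral acyl transfer that should leave the trisubstituted β,γ-alkene where it is.

Step 2
Reactants: 4 2-bromo-1,4-dimethoxybenzene; 3 N-methoxy-N,4-dimethylpent-3-enamide
Product: 7 1-(2,5-dimethoxyphenyl)-4-methylpent-3-en-1-one, via aryllithium 5 (not isolated), via lithium hemiaminal alkoxide 6 (not isolated)
Conditions: n-BuLi (1.05 equiv), THF, −78 °C; then 3, −78 → −20 °C; cold sat. aq. NH4Cl
Reagents that add atoms: none
Why: Bromine–lithium exchange followed by Weinreb ketone synthesis: aryllithium 5 adds only once to amide 3 because the chelated tetrahedral alkoxide 6 survives until the cold, weakly acidic quench, which also keeps the β,γ-alkene of ketone 7 out of conjugation.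

Step 3
Reactants: 7 1-(2,5-dimethoxyphenyl)-4-methylpent-3-en-1-one
Product: 9 (R)-1-(2,5-dimethoxyphenyl)-4-methylpent-3-en-1-ol, via chloroborinate ester 8 (not isolated)
Conditions: (+)-DIP-Cl (1.5 equiv), THF, −25 °C; then HN(CH2CH2OH)2, Et2O, rt
Reagents that add atoms: none
Why: Asymmetric DIP-Cl reduction of an aryl alkyl ketone (β-hydride transfer from an isopinocampheyl group in a six-membered boat transition state with the aryl group in the less hindered position) with the reagent made from (−)-α-pinene should give the (R)-carbinol, as it does for acetophenone-type ketones, and a chlorodialkylborane has no B–H to hydroborate the alkene, so C1' is set here by reagent control.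

Step 4
Reactants: 9 (R)-1-(2,5-dimethoxyphenyl)-4-methylpent-3-en-1-ol; 10 3,4-dimethylpent-3-enoic acid
Product: 11 (R)-1-(2,5-dimethoxyphenyl)-4-methylpent-3-enyl 3,4-dimethylpent-3-enoate
Conditions: DCC, DMAP (cat.), CH2Cl2, 0 °C → rt
Reagents that add atoms: none
Why: Steglich esterification acylates the secondary benzylic hydroxyl at oxygen, so the C1'–O bond is not broken and the (R) configuration is kept, while 0 °C and catalytic DMAP should keep the tetrasubstituted β,γ-alkene of the acid from moving into conjugation.

Step 5
Reactants: 11 (R)-1-(2,5-dimethoxyphenyl)-4-methylpent-3-enyl 3,4-dimethylpent-3-enoate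
Product: 12 (R)-1-(3,6-dioxocyclohexa-1,4-dien-1-yl)-4-methylpent-3-enyl 3,4-dimethylpent-3-enoate
Conditions: CAN (2.5 equiv), MeCN/H2O, 0 °C, short reaction time
Reagents that add atoms: water, O
Why: Oxidative demethylation of a hydroquinone dimethyl ether with cerium(IV) starts by electron transfer from the arene, the most easily oxidised site, and water then attacks the two oxygen-bearing ring carbons of the radical cation with loss of methanol, so a short exposure at 0 °C should leave both alkenes, the ester and C1' untouched.

Step 6
Reactants: 13 succinic anhydride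
Product: 14 2,5-bis(trimethylsilyloxy)furan
Conditions: TMSCl, Et3N, ZnCl2 (cat.), MeCN, rt; filtration and distillation under reduced pressure
Reagents that add atoms: chlorotrimethylsilane, C[Si](C)(C)Cl
Why: Twofold O-silylation of the bis-enol form of the anhydride (soft enolisation with Et3N/ZnCl2 and trapping by TMSCl, as in silyl ketene acetal formation) is driven by the aromaticity of the furan and gives the known, distillable, moisture-sensitive diene, which is used freshly.

Step 7
Reactants: 12 (R)-1-(3,6-dioxocyclohexa-1,4-dien-1-yl)-4-methylpent-3-enyl 3,4-dimethylpent-3-enoate; 14 2,5-bis(trimethylsilyloxy)furan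
Product: 17 (R)-1-(5,8-dihydroxy-1,4-dioxo-1,4-dihydronaphthalen-2-yl)-4-methylpent-3-enyl 3,4-dimethylpent-3-enoate, via oxa-bridged cycloadduct 15 (not isolated), via tetraketone 16 (not isolated)
Conditions: 14 (1.5 equiv), CH2Cl2, −78 °C → rt, Ar, dark; then 0.5 M aq. HCl/THF, 0 °C
Reagents that add atoms: none
Why: The electron-rich diene 14 adds in a normal-demand [4+2] cycloaddition through its two silyloxy-bearing termini to the unsubstituted C5=C6 alkene of quinone 12 and gives the 7-oxanorbornene bis(silyl ketal) 15, in which C4a–C5 and C8–C8a (naphthalene numbering) are made together and the new six-membered carbocycle is closed by the cycloaddition itself. Dilute acid unlocks the silyl ketals, the oxygen bridge opens with loss of hexamethyldisiloxane to tetraketone 16, and two enolisations at C4a–H and C8a–H deliver the aromatic naphthazarin without any oxidant, since 16 and 17 are tautomers. The closest known reaction type is the addition of 2,5-bis(trimethylsilyloxy)furans to p-benzoquinone and 1,4-naphthoquinone, which gives naphthazarin and quinizarin after the same collapse. No stereocentre from this step survives, because the four sp3 centres of 15 all become sp2, and C1' is a spectator whose C–O bond is not touched, so endo/exo and facial selectivity do not matter. The selectivity that does matter is the choice between the two quinone alkenes: the alkyl branch at C2 hinders and deactivates C2=C3, so the symmetric diene should take the free edge, the only adduct that can enolise to a naphthazarin, and the symmetry of the diene together with naphthazarin tautomerism removes any regiochemical question.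

**Compound list**

1 | 4-methylpent-3-enoic acid | CC(C)=CCC(=O)O | starting material
2 | 1-(imidazol-1-yl)-4-methylpent-3-en-1-one (acyl imidazolide, not isolated) | CC(C)=CCC(=O)n1ccnc1 | intermediate
3 | N-methoxy-N,4-dimethylpent-3-enamide | CC(C)=CCC(=O)N(C)OC | intermediate
4 | 2-bromo-1,4-dimethoxybenzene | COc1ccc(OC)c(Br)c1 | starting material
5 | (2,5-dimethoxyphenyl)lithium (not isolated) | [Li]c1cc(OC)ccc1OC | intermediate
6 | lithium 1-(2,5-dimethoxyphenyl)-1-[methoxy(methyl)amino]-4-methylpent-3-en-1-olate (not isolated; transient carbinolamine carbon racemic) | [Li+].[O-]C(CC=C(C)C)(N(C)OC)c1cc(OC)ccc1OC | intermediate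
7 | 1-(2,5-dimethoxyphenyl)-4-methylpent-3-en-1-one | CC(C)=CCC(=O)c1cc(OC)ccc1OC | intermediate
8 | (R)-1-(2,5-dimethoxyphenyl)-4-methylpent-3-enyl chloro(isopinocampheyl)borinate, isopinocampheyl from (−)-α-pinene (not isolated) | C[C@@H]1[C@@H](B(Cl)O[C@H](CC=C(C)C)c2cc(OC)ccc2OC)C[C@H]3C[C@@H]1C3(C)C | intermediate
9 | (R)-1-(2,5-dimethoxyphenyl)-4-methylpent-3-en-1-ol | CC(C)=CC[C@@H](O)c1cc(OC)ccc1OC | intermediate
10 | 3,4-dimethylpent-3-enoic acid | CC(C)=C(C)CC(=O)O | starting material
11 | (R)-1-(2,5-dimethoxyphenyl)-4-methylpent-3-enyl 3,4-dimethylpent-3-enoate | CC(C)=CC[C@@H](OC(=O)CC(C)=C(C)C)c1cc(OC)ccc1OC | intermediate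
12 | (R)-1-(3,6-dioxocyclohexa-1,4-dien-1-yl)-4-methylpent-3-enyl 3,4-dimethylpent-3-enoate | CC(C)=CC[C@@H](OC(=O)CC(C)=C(C)C)C1=CC(=O)C=CC1=O | intermediate
13 | succinic anhydride | O=C1CCC(=O)O1 | starting material
14 | 2,5-bis(trimethylsilyloxy)furan | C[Si](C)(C)Oc1ccc(O[Si](C)(C)C)o1 | intermediate
15 | (R)-1-[5,8-dioxo-1,4-bis(trimethylsilyloxy)-1,4,4a,5,8,8a-hexahydro-1,4-epoxynaphthalen-6-yl]-4-methylpent-3-enyl 3,4-dimethylpent-3-enoate (not isolated; bridgehead and ring-fusion centres form as a mixture and are left unspecified) | CC(C)=CC[C@@H](OC(=O)CC(C)=C(C)C)C1=CC(=O)C2C(C1=O)C3(O[Si](C)(C)C)C=CC2(O[Si](C)(C)C)O3 | intermediate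
16 | (R)-1-(1,4,5,8-tetraoxo-1,4,4a,5,8,8a-hexahydronaphthalen-2-yl)-4-methylpent-3-enyl 3,4-dimethylpent-3-enoate (not isolated; ring-fusion centres unspecified) | CC(C)=CC[C@@H](OC(=O)CC(C)=C(C)C)C1=CC(=O)C2C(C1=O)C(=O)C=CC2=O | intermediate
17 | (R)-1-(5,8-dihydroxy-1,4-dioxo-1,4-dihydronaphthalen-2-yl)-4-methylpent-3-enyl 3,4-dimethylpent-3-enoate | CC(C)=CC[C@@H](OC(=O)CC(C)=C(C)C)C1=CC(=O)c2c(O)ccc(O)c2C1=O | target

**Step count**

Total: 7 steps. Longest linear sequence: 6 steps (1, 2, 3, 4, 5, 7 from 4-methylpent-3-enoic acid); step 6 is a one-step branch.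

**Steps most likely to fail, with fallbacks**

Step 7. The silyloxyfuran may act as a silyl-transfer or conjugate-addition donor instead of a diene. Silyl Lewis acid and the acidic collapse may also ionise the benzylic acyloxy group next to the quinone, with loss of the ester, erosion of the C1' configuration or cyclisation onto the prenyl alkene. The fallback builds the dihydroxy ring on a silyl ether and introduces the ester last; it sets out from alcohol 9 and comes back to the route at 17. Alcohol 9 would be oxidised with CAN in MeCN/H2O at 0 °C to (R)-2-(1-hydroxy-4-methylpent-3-enyl)cyclohexa-2,5-diene-1,4-dione F1. This would be silylated with TESOTf and 2,6-lutidine in CH2Cl2 at −78 °C to (R)-2-[4-methyl-1-(triethylsilyloxy)pent-3-enyl]cyclohexa-2,5-diene-1,4-dione F2. Cycloaddition of F2 with furan 14 under the conditions of step 7, with the acidic collapse also removing the triethylsilyl group, should give (R)-5,8-dihydroxy-2-(1-hydroxy-4-methylpent-3-enyl)naphthalene-1,4-dione F3. Steglich acylation of F3 with acid 10 (DCC, cat. DMAP, CH2Cl2, 0 °C) should then take place only at the side-chain hydroxyl, the peri hydroxyls being locked in hydrogen bonds, and give 17.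

Step 5. Electron-transfer oxidation by cerium(IV) may not stop at the arene: the electron-rich tetrasubstituted alkene of the acyl group may be attacked, nitrate may add, or the radical cation may fragment at the benzylic C–O bond. The fallback replaces oxidative bis-demethylation by hypervalent-iodine oxidation of a para-methoxyphenol; it sets out from Weinreb amide 3 and comes back to the route at quinone 12. Commercial 3-bromo-4-methoxyphenol would be silylated (TBSCl, imidazole) to tert-butyl(3-bromo-4-methoxyphenoxy)dimethylsilane F4. Bromine–lithium exchange and addition to 3 as in step 2 would give 1-[5-(tert-butyldimethylsilyloxy)-2-methoxyphenyl]-4-methylpent-3-en-1-one F5. Reduction with (+)-DIP-Cl as in step 3 would give (R)-1-[5-(tert-butyldimethylsilyloxy)-2-methoxyphenyl]-4-methylpent-3-en-1-ol F6, and Steglich esterification with acid 10 would give (R)-1-[5-(tert-butyldimethylsilyloxy)-2-methoxyphenyl]-4-methylpent-3-enyl 3,4-dimethylpent-3-enoate F7. Buffered desilylation (TBAF, AcOH, THF, 0 °C) would free (R)-1-(5-hydroxy-2-methoxyphenyl)-4-methylpent-3-enyl 3,4-dimethylpent-3-enoate F8. Its hydroxyl is meta to the benzylic carbon and so cannot expel the carboxylate as a quinone methide. PhI(OAc)2 in MeCN/H2O at 0 °C should then convert F8 into 12 with loss of methanol.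

Step 3. Facial discrimination may be incomplete, because the ortho-methoxy group changes the effective size of the aryl group and can coordinate boron. The Lewis-acidic reagent may also move the β,γ-alkene of the ketone into conjugation before reduction. The fallback creates C1' by carbon–carbon bond formation instead of reduction; it sets out from bromide 4 and comes back to the route at alcohol 9. Aryllithium 5, made from 4 as in step 2, would be formylated with DMF to 2,5-dimethoxybenzaldehyde F9. Brown allylation with the B-allyldiisopinocampheylborane derived from (−)-α-pinene (Et2O, −78 °C, oxidative work-up) should give (R)-1-(2,5-dimethoxyphenyl)but-3-en-1-ol F10. Cross-metathesis of F10 with excess 2-methyl-2-butene (second-generation Grubbs catalyst, CH2Cl2, rt to 40 °C) would turn the terminal alkene into the trisubstituted one and give 9.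

**Further compounds**

F1 | step 7 | (R)-2-(1-hydroxy-4-methylpent-3-enyl)cyclohexa-2,5-diene-1,4-dione | CC(C)=CC[C@@H](O)C1=CC(=O)C=CC1=O
F2 | step 7 | (R)-2-[4-methyl-1-(triethylsilyloxy)pent-3-enyl]cyclohexa-2,5-diene-1,4-dione | CC(C)=CC[C@@H](O[Si](CC)(CC)CC)C1=CC(=O)C=CC1=O
F3 | step 7 | (R)-5,8-dihydroxy-2-(1-hydroxy-4-methylpent-3-enyl)naphthalene-1,4-dione | CC(C)=CC[C@@H](O)C1=CC(=O)c2c(O)ccc(O)c2C1=O
F4 | step 5 | tert-butyl(3-bromo-4-methoxyphenoxy)dimethylsilane | COc1ccc(O[Si](C)(C)C(C)(C)C)cc1Br
F5 | step 5 | 1-[5-(tert-butyldimethylsilyloxy)-2-methoxyphenyl]-4-methylpent-3-en-1-one | CC(C)=CCC(=O)c1cc(O[Si](C)(C)C(C)(C)C)ccc1OC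
F6 | step 5 | (R)-1-[5-(tert-butyldimethylsilyloxy)-2-methoxyphenyl]-4-methylpent-3-en-1-ol | CC(C)=CC[C@@H](O)c1cc(O[Si](C)(C)C(C)(C)C)ccc1OC
F7 | step 5 | (R)-1-[5-(tert-butyldimethylsilyloxy)-2-methoxyphenyl]-4-methylpent-3-enyl 3,4-dimethylpent-3-enoate | CC(C)=CC[C@@H](OC(=O)CC(C)=C(C)C)c1cc(O[Si](C)(C)C(C)(C)C)ccc1OC
F8 | step 5 | (R)-1-(5-hydroxy-2-methoxyphenyl)-4-methylpent-3-enyl 3,4-dimethylpent-3-enoate | CC(C)=CC[C@@H](OC(=O)CC(C)=C(C)C)c1cc(O)ccc1OC
F9 | step 3 | 2,5-dimethoxybenzaldehyde | COc1ccc(OC)c(C=O)c1
F10 | step 3 | (R)-1-(2,5-dimethoxyphenyl)but-3-en-1-ol | C=CC[C@@H](O)c1cc(OC)ccc1OC
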